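## Structural features

Ferocaulidin 13 is a drimane-type trans-decalin whose C11 oxygen is etherified with the C7 phenol of a coumarin; drimane numbering is used throughout (ring A = C1–C5 and C10, ring B = C5–C10, C11 = the methylene on C9). Ring A carries an axial secondary hydroxyl at C3 next to the gem-dimethyl carbon C4. Ring B is a cyclohexenone (C6=O, C7=C8 with a methyl on C8) and bears the aryloxymethyl group on C9. Three of the four stereocentres are contiguous (C5–C10–C9, C10 quaternary and joined through C5 to the second quaternary carbon C4), while C3 is insulated from them by C4. The C10 methyl and H-5 are trans, C11 is equatorial on the side of the C10 methyl, and the C3 hydroxyl is axial on the opposite face. The fragile parts are the γ-aryloxymethyl enone (the aryloxide can be expelled through the extended enolate, and C5 and C9 are epimerizable), the coumarin lactone (hydride, hydroxide) and the hindered axial carbinol. The real difficulty is the absolute configuration of the quaternary C10 within the congested C4–C5–C10 array. The key step exploits the fact that ring B (C5–C10, methyls on C8 and C10, oxygen on C6, a one-carbon handle position at C9) is a C2v-symmetric 2,6-dimethylquinone monoketal and that C1–C4 of ring A (gem-dimethyl, C3 oxygen) are a 2-silyloxydiene, so one desymmetrizing annulation forms C4–C5 and C1–C10.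

## Logic of the disconnections

13 ⇒ 11 + 12. The O–C11 bond is cut. C11 is the δ-carbon of the C6 carbonyl through C7=C8–C9, so the ether is the formal 1,6-adduct of a phenol to a linear dienone. The cut removes the coumarin and the C9 stereocentre together and keeps the base-sensitive γ-aryloxy enone out of every earlier step. The forward step must be downhill enough not to revert, and the extended enolate must be protonated at C9 anti to the C10 methyl.

11 ⇒ 9. No skeletal bond is cut: the C6 carbonyl is traded for two C6–OMe bonds and the C5–H bond is returned to the cis configuration. The ketal keeps the ring B carbonyl silent during hydride chemistry, and the cis fusion is what a cycloaddition delivers. C5 therefore need not be controlled when the ring is made, but the trans isomer must be both the kinetic protonation product and the thermodynamic one.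

9 ⇒ 8. The C3–H bond is cut (carbinol to ketone), because the C3 oxygen arrives at the ketone oxidation level. The hydride must reach the correct face of a cis-fused, conformationally ambiguous ring, which calls for reagent control.

8 ⇒ 7. The C2–H bond is exchanged for an O–Si bond (ketone to silyl enol ether). The enol ether is the form in which C3 leaves the annulation and also protects C3 during the olefination.

7 ⇒ 5. The C9=C11 double bond is cut to a C9 ketone. This ketone is the activating group of the dienophile, and C11 becomes a simple one-carbon nucleophile. The forward step needs clean 1,2-addition to a hindered, non-enolizable enone without touching the ketal or the enol ether.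

5 ⇒ 2 + 4. The C4–C5 and C1–C10 bonds are cut, opening ring A. The two fragments are an achiral, symmetrical dienophile and an achiral diene, each one step from a commercial compound. The forward step must distinguish the enantiotopic faces of each enone arm of 2 and overcome the congestion at the dimethylated diene terminus.

2 ⇒ 1. One C6–OMe bond is cut; the monoketal is the oxidation product of a para-methoxyphenol.

4 ⇒ 3. The O–Si bond is cut; the diene is the silyl enol ether of a vinyl ketone with a single enolizable position.

## Other disconnections considered

Alternative 1: The C4–C5 and C9–C10 bonds are cut, unfolding both rings into the acyclic epoxy-diene A1, (R)-10,11-epoxy-(2E,6E)-farnesyl acetate. In the forward sense Cp2TiCl (trivalent titanium, from Cp2TiCl2 and Mn dust) opens the epoxide homolytically at its tertiary carbon. The C4 radical closes 6-endo onto C5, the resulting C10 radical closes 6-endo onto C9, and the C8 radical ends as the exocyclic alkene, giving A2 (11-acetoxy-ent-drim-8(12)-en-3-ol, equatorial C3 hydroxyl).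
- In its favour: the reaction class is established; one step closes both rings with a trans fusion and sets C3, C5, C9 and C10 relative to the epoxide; C11 already carries oxygen, so the aryl ether could be made by a Mitsunobu reaction without any reversible conjugate addition.
- Against it here: A2 has no oxygen at C6. The enone would have to come from alkene isomerization and a late allylic oxidation at the hindered C6 in competition with C9 and C12. The C3 carbinol is the wrong epimer and needs an oxidation/bulky-hydride pair. Radical bicyclizations of this kind usually give monocyclic by-products.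
- Comparison: on ring-fusion and C9 stereocontrol and on precedent this plan is better than the chosen one. The chosen plan is better on the oxidation pattern (C6 oxygen and C7=C8 come with the dienophile) and is expected to be clearly shorter.

Alternative 2: The C5–C10 and C8–C9 bonds are cut, giving the acyclic triene A3, methyl (2E,6R,8Z,10E)-6,9-bis(tert-butyldimethylsilyloxy)-3,7,7-trimethyldodeca-2,8,10-trienoate. On heating, the silyloxydiene (C5=C6–C7=C8) adds intramolecularly to the enoate (C9=C10) and both rings form at once to give A4 (trans-fused, C6 silyl enol ether, C11 ester, C3 epimer, provisional C8 centre).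
- In its favour: two rings, two bonds and the C5/C9/C10 triad are formed in one thermal step without a catalyst. The trans fusion is reached directly. The C6 enol ether can be dehydrogenated with Pd(OAc)2 to the C7=C8 enone, which also erases C8.
- Against it here: the dienophile is a β,β-disubstituted enoate and the diene terminus is neopentyl, so high temperatures are expected, with the risk of silyl enol ether isomerization. Cis/trans and facial selectivity rest on relay from the single C3 stereocentre, which must have the wrong (equatorial) configuration for that purpose and be inverted later. The ester must be reduced and etherified around a sensitive enone. A3 itself needs a long linear synthesis with a geometrically defined (Z)-enol ether.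
- Comparison: this plan is better in rings formed per step and equal or better in resting on a known reaction class. The chosen plan is better in absolute stereocontrol (catalyst-set C10 instead of relay), in the length of the precursor synthesis and in needing no C3 inversion.

Key step: step 3

## Route

Remark on the chemistry: the usual binding model of oxazaborolidinium catalysts relies on an α-C–H contact, which a carbonyl flanked by two α-methyl groups lacks. The (S)-configured catalyst is written as the one assumed to give the (10R)-adduct 5; the mirror-image catalyst, equally accessible, would be used if the sense of induction proved opposite.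

Step 1
Reactants: 1 4-methoxy-2,6-dimethylphenol
Product: 2 4,4-dimethoxy-2,6-dimethylcyclohexa-2,5-dien-1-one
Conditions: PhI(OAc)2 (1.1 equiv), MeOH, 0 °C → rt
Reagents that add atoms: methanol, CO
Why: Oxidative dearomatization of a para-alkoxyphenol with a hypervalent iodine diacetate; methanol captures the aryloxy cation equivalent at the para carbon and gives the symmetrical quinone monoketal, with no stereocentre formed.

Step 2
Reactants: 3 4-methylpent-1-en-3-one
Product: 4 4-methyl-3-(triisopropylsilyloxy)penta-1,3-diene
Conditions: i-Pr3SiOTf (1.1 equiv), Et3N (1.5 equiv), CH2Cl2, 0 °C → rt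
Reagents that add atoms: triisopropylsilyl trifluoromethanesulfonate, CC(C)[Si](C(C)C)(C(C)C)OS(=O)(=O)C(F)(F)F
Why: Soft enolization and O-silylation of a vinyl ketone; the isopropyl methine is the only α-hydrogen, so a single tetrasubstituted enol ether without E/Z ambiguity results, and the bulky silyl group makes the diene stable to storage and to Lewis acids.

Step 3
Reactants: 2 4,4-dimethoxy-2,6-dimethylcyclohexa-2,5-dien-1-one; 4 4-methyl-3-(triisopropylsilyloxy)penta-1,3-diene
Product: 5 (5S,10R)-6,6-dimethoxy-3-(triisopropylsilyloxy)-11-nordrima-2,7-dien-9-one, cis-fused [(4aS,8aR)-4,4-dimethoxy-2,5,5,8a-tetramethyl-6-(triisopropylsilyloxy)-4a,5,8,8a-tetrahydronaphthalen-1(4H)-one]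
Conditions: (S)-3,3-diphenyl-1-(o-tolyl)tetrahydro-1H,3H-pyrrolo[1,2-c][1,3,2]oxazaborole·HNTf2 (20 mol%), 4 (2 equiv), CH2Cl2, –78 → –40 °C
Reagents that add atoms: none
Why: Proposed new method: the cationic oxazaborolidinium binds the single carbonyl (C9) of 2 and polarizes the enone arm C5=C10; the enol-ether carbon C4 of 4, the most nucleophilic terminus of the 2-silyloxydiene, adds to the unsubstituted β-carbon C5, and the boron enolate then closes C10 onto C1 of the transient silyloxyallyl cation, i.e. a strongly asynchronous [4+2] process or a Mukaiyama–Michael/Michael pair that needs no coplanar s-cis diene and so tolerates the terminal dimethyl group. The closest known reaction types are the chiral oxazaborolidinium-catalysed Diels–Alder reaction of 2-(trialkylsilyloxy)butadienes with quinones and quinone monoketals and the achiral Lewis-acid cycloaddition of terminally disubstituted silyloxydienes with hindered enones; the new element is their combination. Ring A is closed suprafacially across C5=C10 (in stepwise terms a 6-(enolexo)-endo-trig Michael closure), which makes the ring fusion cis. C10, the quaternary centre that survives to the target, is set by the catalyst, which must select one of the two enantiotopic faces of the enone arm; C5 follows from the cis addition and is provisional. Regiochemistry needs only the electronic match, because the dienophile is symmetrical, the CMe2 terminus meets the CH carbon and the CH2 terminus meets the methyl-bearing carbon; there is no endo/exo issue since neither diene terminus becomes stereogenic. Ionization of the dimethyl ketal is to be suppressed by the low temperature and by the preference of the boron Lewis acid for the carbonyl oxygen.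

Step 4
Reactants: 5 (5S,10R)-6,6-dimethoxy-3-(triisopropylsilyloxy)-11-nordrima-2,7-dien-9-one
Product: 7 (5R,10R)-6,6-dimethoxy-3-(triisopropylsilyloxy)drima-2,7,9(11)-triene (cis-fused), via lithium β-silylalkoxide 6 (not isolated)
Conditions: Me3SiCH2Li (1.5 equiv), THF, –78 → 0 °C; then KOt-Bu (2 equiv), 0 °C → rt
Reagents that add atoms: (trimethylsilyl)methyllithium, [Li]C[Si](C)(C)C
Why: Peterson olefination: the small organolithium adds 1,2 to the hindered, non-enolizable C9 ketone (the β-carbon C7 is shielded by the ketal), and the potassium alkoxide formed by metal exchange undergoes syn elimination of silanolate to the exocyclic methylene; the basic medium leaves the ketal and the silyl enol ether untouched and no stereocentre is created.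

Step 5
Reactants: 7 (5R,10R)-6,6-dimethoxy-3-(triisopropylsilyloxy)drima-2,7,9(11)-triene
Product: 8 (5R,10R)-6,6-dimethoxydrima-7,9(11)-dien-3-one (cis-fused)
Conditions: Bu4NF (1.2 equiv), AcOH (1.2 equiv), THF, 0 °C
Reagents that add atoms: none
Why: Fluoride cleaves the O–Si bond of the enol ether and the buffered medium protonates the enolate at C2 (silyl enol ether cleavage); the acetic acid buffer keeps the allylic ketal and the diene intact.

Step 6
Reactants: 8 (5R,10R)-6,6-dimethoxydrima-7,9(11)-dien-3-one
Product: 9 (3S,5R,10R)-6,6-dimethoxydrima-7,9(11)-dien-3-ol (cis-fused)
Conditions: (R)-1-methyl-3,3-diphenyltetrahydro-1H,3H-pyrrolo[1,2-c][1,3,2]oxazaborole (0.3 equiv), catecholborane (2 equiv), toluene, –78 → –20 °C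
Reagents that add atoms: none
Why: Corey–Bakshi–Shibata reduction: the catalyst differentiates the quaternary C4 (large) from the C2 methylene (small), and the (R)-catalyst delivers hydride to give the (3S)-carbinol by reagent control, which is preferred here because axial/equatorial arguments for bulky hydrides are unreliable on the conformationally ambiguous cis-fused ketone. Catecholborane does not hydroborate the diene at this temperature, and the ketal masks the ring B carbonyl.

Step 7
Reactants: 9 (3S,5R,10R)-6,6-dimethoxydrima-7,9(11)-dien-3-ol
Product: 11 (3S,5S,10R)-3-hydroxydrima-7,9(11)-dien-6-one (trans-fused), via cis-fused dienone 10 (not isolated)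
Conditions: p-TsOH·H2O (0.3 equiv), THF/H2O (5:1), rt → 50 °C
Reagents that add atoms: water, O
Why: Acid hydrolysis of the allylic dimethyl ketal unveils the C6 ketone as a linear dienone, and acid-catalysed enolization toward C5 then equilibrates the ring fusion. Reprotonation on the face opposite the axial C4 and C10 methyl groups gives the trans-decalin, which should also be the more stable isomer of the 4,4,10-trimethyl-6-oxo system; the quaternary C10 blocks aromatization and C3 is not affected.

Step 8
Reactants: 11 (3S,5S,10R)-3-hydroxydrima-7,9(11)-dien-6-one; 12 umbelliferone (7-hydroxy-2H-chromen-2-one)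
Product: 13 ferocaulidin, (3S,5S,9R,10S)-3-hydroxy-11-[(2-oxo-2H-chromen-7-yl)oxy]drim-7-en-6-one
Conditions: 12 (2 equiv), Cs2CO3 (0.2 equiv), MeCN, rt
Reagents that add atoms: none
Why: Base-catalysed vinylogous oxa-Michael (1,6-) addition: the aryloxide attacks the exocyclic terminus C11, the only accessible electrophilic carbon since the 1,4-site C8 is fully substituted. The extended enolate is protonated at C9 on the face opposite the axial C10 methyl, which places the aryloxymethyl group equatorial (9R) and restores the C7=C8 enone; the weak base and the excess phenol keep the aliphatic hydroxyl and the lactone untouched.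

## Compound list

1 | 4-methoxy-2,6-dimethylphenol | COc1cc(C)c(O)c(C)c1 | starting material
2 | 4,4-dimethoxy-2,6-dimethylcyclohexa-2,5-dien-1-one | COC1(OC)C=C(C)C(=O)C(C)=C1 | intermediate
3 | 4-methylpent-1-en-3-one | C=CC(=O)C(C)C | starting material
4 | 4-methyl-3-(triisopropylsilyloxy)penta-1,3-diene | C=CC(O[Si](C(C)C)(C(C)C)C(C)C)=C(C)C | intermediate
5 | (5S,10R)-6,6-dimethoxy-3-(triisopropylsilyloxy)-11-nordrima-2,7-dien-9-one, cis-fused | CC1=CC(OC)(OC)[C@H]2C(C)(C)C(O[Si](C(C)C)(C(C)C)C(C)C)=CC[C@@]2(C)C1=O | intermediate
6 | lithium alkoxide of the C9 (trimethylsilyl)methyl carbinol of 5 (C9 configuration uncontrolled and of no consequence) | CC1=CC(OC)(OC)[C@H]2C(C)(C)C(O[Si](C(C)C)(C(C)C)C(C)C)=CC[C@@]2(C)C1([O-])C[Si](C)(C)C.[Li+] | intermediate (not isolated)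
7 | (5R,10R)-6,6-dimethoxy-3-(triisopropylsilyloxy)drima-2,7,9(11)-triene, cis-fused | CC1=CC(OC)(OC)[C@H]2C(C)(C)C(O[Si](C(C)C)(C(C)C)C(C)C)=CC[C@@]2(C)C1=C | intermediate
8 | (5R,10R)-6,6-dimethoxydrima-7,9(11)-dien-3-one, cis-fused | CC1=CC(OC)(OC)[C@H]2C(C)(C)C(=O)CC[C@@]2(C)C1=C | intermediate
9 | (3S,5R,10R)-6,6-dimethoxydrima-7,9(11)-dien-3-ol, cis-fused | CC1=CC(OC)(OC)[C@H]2C(C)(C)[C@@H](O)CC[C@@]2(C)C1=C | intermediate
10 | (3S,5R,10R)-3-hydroxydrima-7,9(11)-dien-6-one, cis-fused | CC1=CC(=O)[C@H]2C(C)(C)[C@@H](O)CC[C@@]2(C)C1=C | intermediate (not isolated)
11 | (3S,5S,10R)-3-hydroxydrima-7,9(11)-dien-6-one, trans-fused | CC1=CC(=O)[C@@H]2C(C)(C)[C@@H](O)CC[C@@]2(C)C1=C | intermediate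
12 | umbelliferone (7-hydroxy-2H-chromen-2-one) | O=c1ccc2ccc(O)cc2o1 | starting material
13 | ferocaulidin, (3S,5S,9R,10S)-3-hydroxy-11-[(2-oxo-2H-chromen-7-yl)oxy]drim-7-en-6-one (the change of the C10 descriptor from R to S is a priority effect, not an inversion) | CC1=CC(=O)[C@@H]2C(C)(C)[C@@H](O)CC[C@@]2(C)[C@@H]1COc1ccc2ccc(=O)oc2c1 | target

## Step count and least certain steps

Total: 8 steps. Longest linear sequence: 7 steps (step 1 or step 2, then steps 3–8).

Step 3 (key step).
- What may go wrong: too little reactivity, because the diene cannot become planar s-cis and two quaternary carbons are made around C5; Lewis-acid ionization of the ketal; arrest after the first C–C bond by silyl transfer; weak enantioface discrimination, because the carbonyl has no α-C–H to anchor the catalyst.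
- Fallback in known chemistry (sets out from 2 and 4, returns at 7, replaces steps 3 and 4): an achiral mixed aluminium Lewis acid (AlBr3/Me3Al, toluene/CH2Cl2, low temperature), a known promoter for cycloadditions of terminally disubstituted 2-silyloxydienes with hindered enones, would give the racemic cis adduct, i.e. 5 together with its mirror image ent-5 F1. Lithiated (S)-N,S-dimethyl-S-phenylsulfoximine adds to the C9 carbonyl of both and gives the β-hydroxysulfoximine F2 from 5 and the diastereomeric β-hydroxysulfoximine F3 from F1, which are separated by chromatography. Reductive elimination of F2 with Al(Hg) in wet THF/AcOH gives enantiopure 7, so resolution and methylenation are achieved by one auxiliary.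

Step 6.
- What may go wrong: erosion of reagent control by an opposing intrinsic facial bias of the cis-fused ketone, or sluggish reduction of the α-quaternary ketone by catecholborane.
- Fallback (sets out from 8, returns at 13): the reduction is deferred until the ring system is a rigid trans-decalin. Ketal hydrolysis of 8 with p-TsOH in wet THF gives the cis-dione F4, which equilibrates in the same pot to the trans-dione F5. Addition of 12 (Cs2CO3, MeCN) gives the keto ether F6. LiBH(s-Bu)3 (1.0 equiv, THF, –78 °C) then attacks the C3 ketone from the equatorial direction and gives the axial carbinol 13 under substrate control. The price is a chemoselectivity demand (saturated ketone versus hindered enone and coumarin) in the last step.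

Step 7.
- What may go wrong: slow or incomplete equilibration at C5 (enolization between two quaternary carbons, possibly a small energy gap, transient bridging of the cis isomer by the C3 hydroxyl), and oligomerization of the exocyclic dienone on long exposure to acid.
- Fallback (sets out from 9, returns at 11): C5 is set by kinetic protonation instead of equilibration. Mild hydrolysis (oxalic acid on wet silica gel, CH2Cl2) allows 10 to be isolated. LiN(SiMe3)2 (2.2 equiv, THF, –78 °C) forms the alkoxide and the cross-conjugated C5 enolate, and a hindered phenol quench delivers the proton to the face opposite the axial C4 and C10 methyl groups, giving 11.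

Step 8.
- What may go wrong: reversal of the addition (the aryloxide is a good leaving group from the extended enolate), C-alkylation of the ambident phenoxide, stalling at the deconjugated β,γ-enone, or protonation at C9 from the wrong face.
- Fallback (sets out from 11, returns at 13): the C11 heteroatom bond is made irreversibly and the ether is closed without base. Copper-catalysed conjugate borylation of 11 (CuCl, NaOt-Bu, a bisphosphine, B2pin2, MeOH, THF) should go 1,6 because the β-carbon is fully substituted and give the C11 pinacol boronate F7. Oxidation with NaBO3·4H2O gives the diol F8. A Mitsunobu reaction with 12 (PPh3, diisopropyl azodicarboxylate, THF, 0 °C) etherifies only the primary hydroxyl, since the neopentyl axial C3 carbinol is inert, and gives 13.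

## Further compounds

F1 | step 3 | ent-5, (5R,10S)-6,6-dimethoxy-3-(triisopropylsilyloxy)-11-nordrima-2,7-dien-9-one | CC1=CC(OC)(OC)[C@@H]2C(C)(C)C(O[Si](C(C)C)(C(C)C)C(C)C)=CC[C@]2(C)C1=O
F2 | step 3 | β-hydroxysulfoximine from 5 and (S)-N,S-dimethyl-S-phenylsulfoximine (C9 configuration of no consequence) | CC1=CC(OC)(OC)[C@H]2C(C)(C)C(O[Si](C(C)C)(C(C)C)C(C)C)=CC[C@@]2(C)C1(O)C[S@@](=O)(=NC)c1ccccc1
F3 | step 3 | diastereomeric β-hydroxysulfoximine from F1 and the same (S)-sulfoximine | CC1=CC(OC)(OC)[C@@H]2C(C)(C)C(O[Si](C(C)C)(C(C)C)C(C)C)=CC[C@]2(C)C1(O)C[S@@](=O)(=NC)c1ccccc1
F4 | step 6 | (5R,10R)-drima-7,9(11)-diene-3,6-dione, cis-fused | CC1=CC(=O)[C@H]2C(C)(C)C(=O)CC[C@@]2(C)C1=C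
F5 | step 6 | (5S,10R)-drima-7,9(11)-diene-3,6-dione, trans-fused | CC1=CC(=O)[C@@H]2C(C)(C)C(=O)CC[C@@]2(C)C1=C
F6 | step 6 | (5S,9R,10S)-11-[(2-oxo-2H-chromen-7-yl)oxy]drim-7-ene-3,6-dione | CC1=CC(=O)[C@@H]2C(C)(C)C(=O)CC[C@@]2(C)[C@@H]1COc1ccc2ccc(=O)oc2c1
F0 | step 7 | none | none
F7 | step 8 | (3S,5S,9R,10S)-3-hydroxy-11-(4,4,5,5-tetramethyl-1,3,2-dioxaborolan-2-yl)drim-7-en-6-one | CC1=CC(=O)[C@@H]2C(C)(C)[C@@H](O)CC[C@@]2(C)[C@@H]1CB1OC(C)(C)C(C)(C)O1
F8 | step 8 | (3S,5S,9R,10S)-3,11-dihydroxydrim-7-en-6-one | CC1=CC(=O)[C@@H]2C(C)(C)[C@@H](O)CC[C@@]2(C)[C@@H]1CO
A1 | alternative 1 | (R)-10,11-epoxy-(2E,6E)-farnesyl acetate | CC(=O)OC/C=C(\C)CC/C=C(\C)CC[C@H]1OC1(C)C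
A2 | alternative 1 | 11-acetoxy-ent-drim-8(12)-en-3-ol, equatorial (3R) hydroxyl | C=C1CC[C@@H]2C(C)(C)[C@H](O)CC[C@@]2(C)[C@@H]1COC(C)=O
A3 | alternative 2 | methyl (2E,6R,8Z,10E)-6,9-bis(tert-butyldimethylsilyloxy)-3,7,7-trimethyldodeca-2,8,10-trienoate | COC(=O)/C=C(\C)CC[C@@H](O[Si](C)(C)C(C)(C)C)C(C)(C)/C=C(O[Si](C)(C)C(C)(C)C)/C=C/C
A4 | alternative 2 | methyl 3,6-bis(tert-butyldimethylsilyloxy)-ent-drim-6-en-11-oate, trans-fused, C3 epimer, provisional C8 | C[C@@H]1C=C(O[Si](C)(C)C(C)(C)C)[C@@H]2C(C)(C)[C@H](O[Si](C)(C)C(C)(C)C)CC[C@@]2(C)[C@@H]1C(=O)OC
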